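**Retrosynthetic overview**
- Target 16 is acyclic and comes from its bis(benzyl ether) 15 by hydrogenolysis. Diol 15 comes from LiAlH4 opening of the trans,trans-lactone acetal 14, which frees both CH2OH groups and the menthol auxiliary.
- 14 comes from dithiane 13 by C–S hydrogenolysis. 13 is made in one pot: Michael addition of lithiated dithiane 11 to (5R)-menthyloxybutenolide 10 (key C–C bond, sets C4), then benzylation of enolate 12 with bromide 5 (sets C3).
- Both aryl pieces (dithiane 3, bromide 5) come from syringaldehyde 1 through benzyl ether 2. Butenolide 10 comes from furfural 6 and (−)-menthol 9.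
- Ring order: the only carbocycle/heterocycle built on the skeleton is the temporary butenolide/γ-lactone template (made in step 5, opened in step 9). The dithiane (step 2) is a temporary umpolung ring, removed in step 8.

Assumption: the target is the (2R,3R)-enantiomer (both centres read as R from the SMILES); l-menthyl means (1R,2S,5R)-2-isopropyl-5-methylcyclohexyl.

**Step 1**
Reactants: 1 syringaldehyde (4-hydroxy-3,5-dimethoxybenzaldehyde)
Product: 2 4-(benzyloxy)-3,5-dimethoxybenzaldehyde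
Conditions: BnBr (1.2 eq), K2CO3 (2 eq), DMF, 60 °C
Reagents that add atoms: benzyl bromide, BrCc1ccccc1
Why: Williamson ether synthesis; the acidic 2,6-dimethoxyphenoxide is cleanly O-alkylated by the benzylic bromide and the aldehyde is untouched.

**Step 2**
Reactants: 2 4-(benzyloxy)-3,5-dimethoxybenzaldehyde
Product: 3 2-[4-(benzyloxy)-3,5-dimethoxyphenyl]-1,3-dithiane
Conditions: HS(CH2)3SH (1.1 eq), BF3·OEt2 (0.2 eq), CH2Cl2, 0 °C to rt
Reagents that add atoms: propane-1,3-dithiol, SCCCS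
Why: Lewis-acid-catalysed dithioacetalisation gives the Corey–Seebach acyl-anion precursor; the aryl benzyl ether tolerates catalytic BF3 at this temperature.

**Step 3**
Reactants: 2 4-(benzyloxy)-3,5-dimethoxybenzaldehyde
Product: 4 [4-(benzyloxy)-3,5-dimethoxyphenyl]methanol
Conditions: NaBH4, MeOH–THF, 0 °C
Reagents that add atoms: none
Why: Chemoselective borohydride reduction of the aldehyde; nothing else in the molecule is reducible.

**Step 4**
Reactants: 4 [4-(benzyloxy)-3,5-dimethoxyphenyl]methanol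
Product: 5 4-(benzyloxy)-3,5-dimethoxybenzyl bromide (2-(benzyloxy)-5-(bromomethyl)-1,3-dimethoxybenzene)
Conditions: PBr3 (0.4 eq), CH2Cl2, 0 °C; used fresh
Reagents that add atoms: phosphorus tribromide, BrP(Br)Br
Why: Bromination of an activated benzylic alcohol via its bromophosphite (SN2); the ethers are inert to PBr3 at 0 °C.

**Step 5**
Reactants: 6 furfural
Product: 8 racemic 5-hydroxyfuran-2(5H)-one, via furfural endoperoxide 7 (not isolated)
Conditions: O2, rose bengal (cat.), MeOH, visible light, 20 °C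
Reagents that add atoms: dioxygen, O=O
Why: Dye-sensitised singlet-oxygen [4+2] cycloaddition to the furan, then methanolysis and fragmentation of the endoperoxide, which expels the formyl carbon as methyl formate and leaves the pseudo-acid; no lasting stereocentre is set.

**Step 6**
Reactants: 8 racemic 5-hydroxyfuran-2(5H)-one; 9 (−)-menthol
Product: 10 (5R)-5-(l-menthyloxy)furan-2(5H)-one
Conditions: CSA (cat.), toluene, Dean–Stark reflux; crystallise from petroleum ether at −20 °C; re-equilibrate the mother liquor (cat. TsOH) and recrystallise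
Reagents that add atoms: none
Why: Acid-catalysed acetalisation of the pseudo-acid gives both C5 epimers, which interconvert through the oxocarbenium ion; the (5R)-epimer crystallises, so crystallisation with recycling delivers a single diastereomer.

**Step 7**
Reactants: 3 2-[4-(benzyloxy)-3,5-dimethoxyphenyl]-1,3-dithiane; 10 (5R)-5-(l-menthyloxy)furan-2(5H)-one; 5 4-(benzyloxy)-3,5-dimethoxybenzyl bromide
Product: 13 (3R,4R,5R)-3-[4-(benzyloxy)-3,5-dimethoxybenzyl]-4-{2-[4-(benzyloxy)-3,5-dimethoxyphenyl]-1,3-dithian-2-yl}-5-(l-menthyloxy)dihydrofuran-2(3H)-one, via 2-lithio-2-aryl-1,3-dithiane 11 (not isolated), via lithium lactone enolate 12 (not isolated)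
Conditions: n-BuLi (1.05 eq), THF, −78 to −20 °C; then 10, −78 °C; then 5 (1.3 eq), DMPU, −78 °C to rt; aq. NH4Cl
Reagents that add atoms: n-butyllithium, [Li]CCCC (supplies only the lithium of 11 and 12; none of its atoms remain in 13)
Why: Tandem Michael addition/enolate alkylation: the soft Corey–Seebach anion adds 1,4 to the butenolide anti to the C5 menthyloxy group (sets C4), and the enolate is then benzylated anti to the bulky C4 substituent (sets C3), giving the trans,trans lactone.

**Step 8**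
Reactants: 13 the dithianyl lactone from step 7
Product: 14 (3R,4R,5R)-3,4-bis[4-(benzyloxy)-3,5-dimethoxybenzyl]-5-(l-menthyloxy)dihydrofuran-2(3H)-one
Conditions: NiCl2·6H2O (10 eq), NaBH4 (30 eq), MeOH–THF, 0 °C to rt
Reagents that add atoms: none
Why: Nickel boride reductive desulfurisation (Mozingo-type) turns the dithioacetal carbon into CH2 while sparing the benzyl ethers and the lactone acetal; the trans arrangement is also the thermodynamic one, so no epimerisation is expected.

**Step 9**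
Reactants: 14 the trans,trans-dibenzyl lactone acetal
Product: 15 (2R,3R)-2,3-bis[4-(benzyloxy)-3,5-dimethoxybenzyl]butane-1,4-diol
Conditions: LiAlH4 (4 eq), THF, 0 °C to reflux; Fieser work-up; menthol removed by chromatography
Reagents that add atoms: none
Why: Exhaustive hydride reduction of the γ-alkoxy lactone takes both the carbonyl carbon and the masked aldehyde carbon (with loss of mentholate) to CH2OH faster than any enolisation, so both stereocentres are carried through unchanged.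

**Step 10**
Reactants: 15 (2R,3R)-2,3-bis[4-(benzyloxy)-3,5-dimethoxybenzyl]butane-1,4-diol
Product: 16 5,5'-dimethoxysecoisolariciresinol, (2R,3R)-2,3-bis(4-hydroxy-3,5-dimethoxybenzyl)butane-1,4-diol
Conditions: H2 (1 atm), 10% Pd/C, EtOH–EtOAc, rt
Reagents that add atoms: none
Why: Catalytic hydrogenolysis of the two aryl benzyl ethers; no other group is reducible and the stereocentres are not involved.

**Compound list**
1 | syringaldehyde (4-hydroxy-3,5-dimethoxybenzaldehyde) | COc1cc(C=O)cc(OC)c1O | starting material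
2 | 4-(benzyloxy)-3,5-dimethoxybenzaldehyde | COc1cc(C=O)cc(OC)c1OCc1ccccc1 | intermediate
3 | 2-[4-(benzyloxy)-3,5-dimethoxyphenyl]-1,3-dithiane | COc1cc(cc(OC)c1OCc1ccccc1)C1SCCCS1 | intermediate
4 | [4-(benzyloxy)-3,5-dimethoxyphenyl]methanol | COc1cc(CO)cc(OC)c1OCc1ccccc1 | intermediate
5 | 4-(benzyloxy)-3,5-dimethoxybenzyl bromide | COc1cc(CBr)cc(OC)c1OCc1ccccc1 | intermediate
6 | furfural | O=Cc1ccco1 | starting material
7 | furfural endoperoxide (1-formyl-2,3,7-trioxabicyclo[2.2.1]hept-5-ene, racemic) | O=CC12OOC(C=C1)O2 | intermediate (not isolated)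
8 | 5-hydroxyfuran-2(5H)-one (racemic) | OC1OC(=O)C=C1 | intermediate
9 | (−)-menthol, (1R,2S,5R)-2-isopropyl-5-methylcyclohexanol | C[C@@H]1CC[C@H]([C@@H](C1)O)C(C)C | starting material
10 | (5R)-5-(l-menthyloxy)furan-2(5H)-one | C[C@@H]1CC[C@H]([C@@H](C1)O[C@@H]2OC(=O)C=C2)C(C)C | intermediate
11 | 2-lithio-2-[4-(benzyloxy)-3,5-dimethoxyphenyl]-1,3-dithiane | [Li]C1(SCCCS1)c1cc(OC)c(OCc2ccccc2)c(OC)c1 | intermediate (not isolated)
12 | lithium enolate of (4R,5R)-4-{2-[4-(benzyloxy)-3,5-dimethoxyphenyl]-1,3-dithian-2-yl}-5-(l-menthyloxy)dihydrofuran-2(3H)-one | C[C@@H]1CC[C@H]([C@@H](C1)O[C@@H]2OC(O[Li])=C[C@H]2C3(SCCCS3)c4cc(OC)c(OCc5ccccc5)c(OC)c4)C(C)C | intermediate (not isolated)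
13 | (3R,4R,5R)-3-[4-(benzyloxy)-3,5-dimethoxybenzyl]-4-{2-[4-(benzyloxy)-3,5-dimethoxyphenyl]-1,3-dithian-2-yl}-5-(l-menthyloxy)dihydrofuran-2(3H)-one | C[C@@H]1CC[C@H]([C@@H](C1)O[C@@H]2OC(=O)[C@H](Cc3cc(OC)c(OCc4ccccc4)c(OC)c3)[C@H]2C5(SCCCS5)c6cc(OC)c(OCc7ccccc7)c(OC)c6)C(C)C | intermediate
14 | (3R,4R,5R)-3,4-bis[4-(benzyloxy)-3,5-dimethoxybenzyl]-5-(l-menthyloxy)dihydrofuran-2(3H)-one | C[C@@H]1CC[C@H]([C@@H](C1)O[C@@H]2OC(=O)[C@H](Cc3cc(OC)c(OCc4ccccc4)c(OC)c3)[C@H]2Cc5cc(OC)c(OCc6ccccc6)c(OC)c5)C(C)C | intermediate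
15 | (2R,3R)-2,3-bis[4-(benzyloxy)-3,5-dimethoxybenzyl]butane-1,4-diol | COc1cc(C[C@@H](CO)[C@H](CO)Cc2cc(OC)c(OCc3ccccc3)c(OC)c2)cc(OC)c1OCc1ccccc1 | intermediate
16 | 5,5'-dimethoxysecoisolariciresinol, (2R,3R)-2,3-bis(4-hydroxy-3,5-dimethoxybenzyl)butane-1,4-diol | COc1cc(C[C@@H](CO)[C@H](CO)Cc2cc(OC)c(O)c(OC)c2)cc(OC)c1O | target

**Totals**
Total steps: 10. Longest linear sequence: 7 steps (steps 1, 3, 4, 7, 8, 9, 10; 1 → 2 → 4 → 5 → 13 → 14 → 15 → 16).

**Three steps most likely to fail, with fallbacks**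

Step 7 (tandem Michael addition/alkylation). The risk is sluggish or messy benzylation of the hindered enolate by the labile bromide 5. The fallback sets out from 3 and 10 and uses aldehyde 2 as the electrophile, so the second C–C bond is made by an aldol addition instead of an SN2 reaction. Enolate 12 is generated as before and trapped at −78 °C with 2 to give the carbinol lactone (3S,4R,5R)-3-{[4-(benzyloxy)-3,5-dimethoxyphenyl](hydroxy)methyl}-4-{2-[4-(benzyloxy)-3,5-dimethoxyphenyl]-1,3-dithian-2-yl}-5-(l-menthyloxy)dihydrofuran-2(3H)-one F1 (carbinol epimers, same ring configuration as 13). Nickel boride desulfurisation gives the hydroxy lactone (3S,4R,5R)-3-{[4-(benzyloxy)-3,5-dimethoxyphenyl](hydroxy)methyl}-4-[4-(benzyloxy)-3,5-dimethoxybenzyl]-5-(l-menthyloxy)dihydrofuran-2(3H)-one F2. LiAlH4 then gives the triol (2R,3R)-1-[4-(benzyloxy)-3,5-dimethoxyphenyl]-3-[4-(benzyloxy)-3,5-dimethoxybenzyl]-2-(hydroxymethyl)butane-1,4-diol F3. Hydrogenolysis (H2, Pd/C, EtOH–AcOH) removes both benzyl ethers and the activated para-hydroxybenzylic hydroxyl in one operation, and the route comes back at 16.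

Step 8 (nickel boride desulfurisation). The risks are incomplete C–S cleavage and borohydride attack on the lactone acetal. The fallback sets out from 13 and reverses the order, so that desulfurisation is done on a robust diol with preformed Raney nickel. LiAlH4 in THF first gives the dithiane diol (2R,3R)-2-[4-(benzyloxy)-3,5-dimethoxybenzyl]-3-{2-[4-(benzyloxy)-3,5-dimethoxyphenyl]-1,3-dithian-2-yl}butane-1,4-diol F4 and releases menthol. Raney nickel (W-2) in refluxing EtOH then gives 15, where the route is rejoined; any material that has lost a benzyl group converges on 16 in step 10.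

Step 6 (acetalisation and crystallisation of the single diastereomer 10). All absolute configuration depends on this step. The fallback sets out from aldehyde 2 and replaces the chiral template by catalytic asymmetric hydrogenation. Stobbe condensation of 2 with dimethyl succinate (NaOMe, MeOH, reflux) gives the half-ester (E)-4-[4-(benzyloxy)-3,5-dimethoxyphenyl]-3-(methoxycarbonyl)but-3-enoic acid F5. Hydrogenation with a cationic Rh(I)/chiral diphosphine catalyst (for example (4S,5S)-MOD-DIOP; the ligand hand that gives the (R)-acid must be confirmed by the rotation of the derived lactone) gives (3R)-4-[4-(benzyloxy)-3,5-dimethoxyphenyl]-3-(methoxycarbonyl)butanoic acid F6. Reduction of the ester in the potassium carboxylate with Ca(BH4)2 (CaCl2/NaBH4, EtOH), then acid lactonisation, gives (4R)-4-[4-(benzyloxy)-3,5-dimethoxybenzyl]dihydrofuran-2(3H)-one F7. Enolisation with LDA (THF, −78 °C) and trans-selective alkylation with bromide 5 gives (3R,4R)-3,4-bis[4-(benzyloxy)-3,5-dimethoxybenzyl]dihydrofuran-2(3H)-one F8. LiAlH4 reduction brings the route back at 15.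

**Further compounds**
F1 | step 7 | (3S,4R,5R)-3-{[4-(benzyloxy)-3,5-dimethoxyphenyl](hydroxy)methyl}-4-{2-[4-(benzyloxy)-3,5-dimethoxyphenyl]-1,3-dithian-2-yl}-5-(l-menthyloxy)dihydrofuran-2(3H)-one (carbinol epimers) | C[C@@H]1CC[C@H]([C@@H](C1)O[C@@H]2OC(=O)[C@H](C(O)c3cc(OC)c(OCc4ccccc4)c(OC)c3)[C@H]2C5(SCCCS5)c6cc(OC)c(OCc7ccccc7)c(OC)c6)C(C)C
F2 | step 7 | (3S,4R,5R)-3-{[4-(benzyloxy)-3,5-dimethoxyphenyl](hydroxy)methyl}-4-[4-(benzyloxy)-3,5-dimethoxybenzyl]-5-(l-menthyloxy)dihydrofuran-2(3H)-one (carbinol epimers) | C[C@@H]1CC[C@H]([C@@H](C1)O[C@@H]2OC(=O)[C@H](C(O)c3cc(OC)c(OCc4ccccc4)c(OC)c3)[C@H]2Cc5cc(OC)c(OCc6ccccc6)c(OC)c5)C(C)C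
F3 | step 7 | (2R,3R)-1-[4-(benzyloxy)-3,5-dimethoxyphenyl]-3-[4-(benzyloxy)-3,5-dimethoxybenzyl]-2-(hydroxymethyl)butane-1,4-diol (C1 epimers) | COc1cc(C[C@@H](CO)[C@H](CO)C(O)c2cc(OC)c(OCc3ccccc3)c(OC)c2)cc(OC)c1OCc1ccccc1
F4 | step 8 | (2R,3R)-2-[4-(benzyloxy)-3,5-dimethoxybenzyl]-3-{2-[4-(benzyloxy)-3,5-dimethoxyphenyl]-1,3-dithian-2-yl}butane-1,4-diol | COc1cc(C[C@@H](CO)[C@H](CO)C2(SCCCS2)c3cc(OC)c(OCc4ccccc4)c(OC)c3)cc(OC)c1OCc5ccccc5
F5 | step 6 | (E)-4-[4-(benzyloxy)-3,5-dimethoxyphenyl]-3-(methoxycarbonyl)but-3-enoic acid | COC(=O)/C(CC(=O)O)=C/c1cc(OC)c(OCc2ccccc2)c(OC)c1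
F6 | step 6 | (3R)-4-[4-(benzyloxy)-3,5-dimethoxyphenyl]-3-(methoxycarbonyl)butanoic acid | COC(=O)[C@@H](CC(=O)O)Cc1cc(OC)c(OCc2ccccc2)c(OC)c1
F7 | step 6 | (4R)-4-[4-(benzyloxy)-3,5-dimethoxybenzyl]dihydrofuran-2(3H)-one | O=C1C[C@@H](Cc2cc(OC)c(OCc3ccccc3)c(OC)c2)CO1
F8 | step 6 | (3R,4R)-3,4-bis[4-(benzyloxy)-3,5-dimethoxybenzyl]dihydrofuran-2(3H)-one | O=C1OC[C@H](Cc2cc(OC)c(OCc3ccccc3)c(OC)c2)[C@H]1Cc4cc(OC)c(OCc5ccccc5)c(OC)c4
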